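Whatever form it takes on the way, each G charged has either become Z or has not, so the fraction left in any flask is the charge minus [Z], over the charge.

| flask | G | Q | time |
|---|---|---|---|
| green | 0.300 M | 0.00900 M |  |
| amber | 0.300 M | 0.0130 M |  |
| grey | 0.600 M | 0.00900 M |  |
| red | 1.00 M | 0.00900 M | 18 min |

| run | time / min | [Z] / M |
|---|---|---|
| green run | 0.80 | 0.0122 |
| green run | 2.4 | 0.0355 |
| green run | 4.6 | 0.0649 |
| green run | 7.4 | 0.0984 |
| green run | 11 | 0.1316 |
| green run | 14 | 0.1550 |
| green run | 18 | 0.1801 |
| amber run | 0.80 | 0.0156 |
| amber run | 2.4 | 0.0451 |
| amber run | 4.6 | 0.0829 |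
| amber run | 7.4 | 0.1209 |
| amber run | 11 | 0.1592 |
| amber run | 14 | 0.1846 |
| amber run | 18 | 0.2116 |
| grey run | 0.80 | 0.0218 |
| grey run | 2.4 | 0.0602 |
| grey run | 4.6 | 0.1087 |
| grey run | 7.4 | 0.1688 |
| grey run | 11 | 0.2338 |
| grey run | 14 | 0.2808 |
| grey run | 18 | 0.3332 |

(scatter of a reading: 9 × 10⁻⁴ M)

* the exponent of [Q] in the starting rate at the charge of the green run (at the point where two percent of the G have become Z)
* the exponent of [G] in the starting rate at the charge of the green run (at the point where two percent of the G have become Z) (one fixed amount of Z, the same in the runs compared)
* Z in the red run at 18 min, as a share of the G charged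

- Overall: G -> Z, with Q as catalyst.
- Constant volume, constant temperature.
- The analysis sees a species whether free or bound.
- An order is taken over about fifteen percent of the charge, up and down.

We work with that fraction left. Its logarithm, taken with the sign turned and divided by the time, we call the drain constant (an apparent first-order constant). The last reading of the grey flask gives 0.0450 min⁻¹. The green flask gives 0.0510 min⁻¹ at 18 min and 0.0530 min⁻¹ at 4.6 min, so in the green flask the constant barely moves with time, and one number can stand for the run. The amber flask gives 0.0679 min⁻¹.

Each link now uses the last. Amber against green gives an exponent of 0.780 for [Q]. Grey against green, with the rate being the constant times the charge, gives 0.822 for [G], as an average from 0.300 M to 0.600 M. Holding that exponent up to 1.00 M gives the red flask a constant of 0.0411 min⁻¹ and 52.3% made by 18 min.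

That held exponent is the weak link. No run stands above 0.600 M, so this exponent is being carried beyond the charges it was read from. We therefore draw the reciprocal of the constant as a straight line in the charge instead. That line gives the red flask 0.0390 min⁻¹ and 50.4%, lower than the first figure, and this is the number we commit to.

The forecast gives 0.72 and 0.8 for the exponents and 48.5% for the red flask, a little below our figure, and says of the order in G: “This points to partial saturation.”

The red flask gives 49.4%, with exponents of 0.77 for [Q] and 0.80 for [G].

    Q + G ⇌ QG (47.22 M⁻¹ min⁻¹, 14.16 min⁻¹)
    QG → Z + Q (6.240 min⁻¹)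
    2 Q → 2 Vy (5.604 M⁻¹ min⁻¹)
    2 Q ⇌ Q2, settled at all times (92.70 M⁻¹)

A fit with the main steps alone leaves a root mean square residual of 4.2 times the scatter. The red result leaves a fraction of 50.6%, which is a drain constant of 0.0378 min⁻¹, a little lower than our 0.0390 min⁻¹. In the grey flask, ln(2) over 0.0450 min⁻¹ gives 15.4 min for the fraction left to halve, and the Z made in the grey flask came to half of its charge at 15.3 min.

(The earlier runs and the new flask were computed from invented constants; noise was put on by code.)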